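**Plan**
- Retrosynthesis: the O7–Si bond is cut first, then ring A at C4a–C5 and C8–C8a (retro-[4+2] after formal return of Me2NH and PhSO2H). The remaining pyranone is cut at its C–S bond and at the C3–C1' biaryl bond, back to 4H-pyran-4-one; the diene goes back to methoxyacetone.
- Enabling feature: ring A carries hydrogen at C5 and C8 and neighbouring oxygens at C6 (OMe) and C7 (OH). This is the footprint of a butadiene oxygenated on both inner carbons laid across the C4a–C8a bond of ring C.
- Forward order: ring C is bought, dibrominated, joined to aryl ring B by cross-coupling and armed with a phenylsulfonyl group. The diene is made in two steps, ring A is built last by cycloaddition and double elimination, and desilylation ends the route.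
- Stereochemistry: the target has no stereocentre. The stereocentres of the cycloadduct vanish on aromatisation, and only the enamine geometry of the diene matters.

Key step: step 6

Assumption: chromone numbering (O1 to C8a) is used for the target; the enaminone and the diene are taken in their thermodynamically preferred geometry (NMe2 trans to the carbonyl-derived carbon), which is the one the cycloaddition needs.

**Step 1**
Reactants: 1 4H-pyran-4-one
Product: 2 3,5-dibromo-4H-pyran-4-one
Conditions: Br2 (2.2 equiv), CH2Cl2, 0 °C to rt; then pyridine (2.5 equiv), 0 °C to rt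
Reagents that add atoms: bromine, BrBr
Why: Bromine adds to each enol-ether-like C=C of the pyranone and base-induced loss of HBr restores the ring (addition–elimination α-bromination, as used on chromones and 4-pyranones); the symmetry of 1 makes the second bromination unambiguous.

**Step 2**
Reactants: 2 3,5-dibromo-4H-pyran-4-one (threefold excess); 3 3,4,5-trimethoxyphenylboronic acid
Product: 4 3-bromo-5-(3,4,5-trimethoxyphenyl)-4H-pyran-4-one
Conditions: Pd(PPh3)4 (5 mol %), K3PO4 (2 equiv), toluene/H2O (10:1), 70 °C; excess 2 recovered
Reagents that add atoms: none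
Why: Suzuki–Miyaura coupling at an α-bromo-enone C(sp2)–Br bond, the reaction used on 3-halochromones to make isoflavones; the excess of symmetric dibromide should hold back the second arylation.

**Step 3**
Reactants: 4 3-bromo-5-(3,4,5-trimethoxyphenyl)-4H-pyran-4-one; 5 sodium benzenesulfinate
Product: 6 3-(phenylsulfonyl)-5-(3,4,5-trimethoxyphenyl)-4H-pyran-4-one
Conditions: CuI (10 mol %), sodium L-prolinate (20 mol %), DMSO, 90 °C
Reagents that add atoms: none
Why: Ullmann-type C–S coupling of a sulfinate salt with an alkenyl/aryl bromide under monovalent copper catalysis should place the sulfone on the carbon that bore bromine, at the right oxidation level and without an oxidation step.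

**Step 4**
Reactants: 7 methoxyacetone (1-methoxypropan-2-one)
Product: 8 (3Z)-4-(dimethylamino)-3-methoxybut-3-en-2-one
Conditions: Me2NCH(OMe)2 (1.5 equiv), neat, 100 °C, MeOH distilled off
Reagents that add atoms: N,N-dimethylformamide dimethyl acetal, COC(OC)N(C)C
Why: Amide-acetal condensation (enaminone formation) is expected at the methylene activated by both the carbonyl and the methoxy group, the site at which α-alkoxy and α-aryloxy acetones react; the push–pull alkene should settle with NMe2 trans to the acetyl group.

**Step 5**
Reactants: 8 (3Z)-4-(dimethylamino)-3-methoxybut-3-en-2-one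
Product: 9 (1Z)-3-[(tert-butyldimethylsilyl)oxy]-2-methoxy-N,N-dimethylbuta-1,3-dien-1-amine
Conditions: KN(SiMe3)2 (1.05 equiv), THF, −78 °C; then TBSCl, −78 °C to rt; non-aqueous work-up, short-path distillation
Reagents that add atoms: tert-butyldimethylsilyl chloride, CC(C)(C)[Si](C)(C)Cl
Why: Kinetic deprotonation of the only enolisable position (the acetyl methyl group) and O-silylation of the potassium dienolate is the standard preparation of 1-amino-3-siloxybutadienes.

**Step 6**
Reactants: 6 3-(phenylsulfonyl)-5-(3,4,5-trimethoxyphenyl)-4H-pyran-4-one; 9 (1Z)-3-[(tert-butyldimethylsilyl)oxy]-2-methoxy-N,N-dimethylbuta-1,3-dien-1-amine (1.5 equiv)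
Product: 11 7-[(tert-butyldimethylsilyl)oxy]-6-methoxy-3-(3,4,5-trimethoxyphenyl)-4H-chromen-4-one, via cis-fused cycloadduct 10 (not isolated)
Conditions: toluene, 0 to 40 °C; then pyridinium p-toluenesulfonate (0.2 equiv), 80 °C
Reagents that add atoms: none
Why: Proposed new method: the electron-rich diene 9 should add in a normal-demand, concerted but asynchronous [4+2] cycloaddition across the C2=C3 bond of 6, whose LUMO is lowered by the C4 carbonyl and by the sulfonyl group on the same alkene; the closest known reaction type is the Diels–Alder reaction of 3-acceptor-substituted chromones with 1-hetero-3-siloxydienes, which gives xanthones after elimination, moved here to a monocyclic 4-pyranone. Ring A closes as a six-membered carbocycle by intermolecular [4+2] annulation onto ring C, the CH2 terminus of the diene bonding to the oxygen-bearing β-carbon (future C8a) and the amino-bearing terminus to the sulfonyl-bearing carbon (future C4a). Regiochemistry, with the siloxy carbon ending as C7 and the methoxy carbon as C6, relies on the matched 1-amino and 3-siloxy donors putting the largest HOMO coefficient on the CH2 terminus against the weaker opposing influence of the 2-methoxy group, and site selectivity relies on the sulfonyl group, which activates only one of the two ring alkenes while the other bears the donor aryl ring. The stereocentres of cis-fused adduct 10 are erased in the same flask, so endo/exo and facial selectivity are irrelevant and no stereocentre has to be controlled. With catalytic pyridinium acid the allylic amine should leave in a vinylogous 1,4-elimination pushed by the silyl enol ether, and the resulting cyclohexadiene should lose benzenesulfinic acid across C4a–C8a through a para-methoxy-stabilised arenium-like transition state, aromatisation being the driving force, so no oxidant is needed and silicon stays on O7. The cycloaddition is run to completion before the acid is added so that liberated dimethylamine, which ends as its sulfinate salt, never meets the electrophilic pyranone 6.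

**Step 7**
Reactants: 11 7-[(tert-butyldimethylsilyl)oxy]-6-methoxy-3-(3,4,5-trimethoxyphenyl)-4H-chromen-4-one
Product: 12 7-hydroxy-6-methoxy-3-(3,4,5-trimethoxyphenyl)-4H-chromen-4-one (target)
Conditions: Bu4NF (1.1 equiv), AcOH (1.2 equiv), THF, 0 °C
Reagents that add atoms: none
Why: Fluoride-induced cleavage of an aryl silyl ether should be fast here because the 7-phenoxide is a vinylogous carboxylate, and the acetic acid buffer protects the base-sensitive pyranone ring.

**Compound list**
1 | 4H-pyran-4-one | O=c1ccocc1 | starting material
2 | 3,5-dibromo-4H-pyran-4-one | O=c1c(Br)cocc1Br | intermediate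
3 | 3,4,5-trimethoxyphenylboronic acid | COc1cc(B(O)O)cc(OC)c1OC | starting material
4 | 3-bromo-5-(3,4,5-trimethoxyphenyl)-4H-pyran-4-one | COc1cc(-c2cocc(Br)c2=O)cc(OC)c1OC | intermediate
5 | sodium benzenesulfinate | [Na+].[O-]S(=O)c1ccccc1 | starting material
6 | 3-(phenylsulfonyl)-5-(3,4,5-trimethoxyphenyl)-4H-pyran-4-one | COc1cc(-c2cocc(S(=O)(=O)c3ccccc3)c2=O)cc(OC)c1OC | intermediate
7 | methoxyacetone (1-methoxypropan-2-one) | COCC(C)=O | starting material
8 | (3Z)-4-(dimethylamino)-3-methoxybut-3-en-2-one (NMe2 and OMe cis) | CN(C)/C=C(\OC)C(C)=O | intermediate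
9 | (1Z)-3-[(tert-butyldimethylsilyl)oxy]-2-methoxy-N,N-dimethylbuta-1,3-dien-1-amine (NMe2 trans to the siloxyvinyl group) | CN(C)/C=C(\OC)C(=C)O[Si](C)(C)C(C)(C)C | intermediate
10 | 7-[(tert-butyldimethylsilyl)oxy]-5-(dimethylamino)-6-methoxy-4a-(phenylsulfonyl)-3-(3,4,5-trimethoxyphenyl)-4a,5,8,8a-tetrahydro-4H-chromen-4-one; racemic, 8a-H cis to the 4a-sulfonyl group, C5 epimers not assigned; formed in the flask, not isolated | COC1=C(O[Si](C)(C)C(C)(C)C)C[C@@H]2OC=C(c3cc(OC)c(OC)c(OC)c3)C(=O)[C@]2(S(=O)(=O)c3ccccc3)C1N(C)C | intermediate
11 | 7-[(tert-butyldimethylsilyl)oxy]-6-methoxy-3-(3,4,5-trimethoxyphenyl)-4H-chromen-4-one | COc1cc2c(=O)c(-c3cc(OC)c(OC)c(OC)c3)coc2cc1O[Si](C)(C)C(C)(C)C | intermediate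
12 | 7-hydroxy-6-methoxy-3-(3,4,5-trimethoxyphenyl)-4H-chromen-4-one | COc1cc2c(=O)c(-c3cc(OC)c(OC)c(OC)c3)coc2cc1O | target

**Totals**
Total step count: 7. Longest linear sequence: 5 steps (steps 1, 2, 3, 6, 7); the diene arm is 2 steps (4, 5) before the convergent step 6.

**Steps most likely to fail**

Step 6. The diene may be diverted into a stepwise conjugate addition followed by opening of the pyranone ring, or into an inverse-demand hetero-Diels–Alder reaction at the sulfonyl enone. The aromatisation may also stop after loss of the amine, and the silyl group may be lost early (harmless, since step 7 removes it anyway). The fallback uses known chemistry and buys ring A instead of building it; it sets out from boronic acid 3 and comes back to the route at target 12. Purchased 1-(2,4-dihydroxy-5-methoxyphenyl)ethanone F1 would be benzylated at the non-chelated 4-hydroxyl (BnBr, K2CO3, acetone) to give 1-[4-(benzyloxy)-2-hydroxy-5-methoxyphenyl]ethanone F2. Condensation with DMF dimethyl acetal would give (E)-1-[4-(benzyloxy)-2-hydroxy-5-methoxyphenyl]-3-(dimethylamino)prop-2-en-1-one F3. Iodine-induced cyclisation (I2, CHCl3, rt) would give 7-(benzyloxy)-3-iodo-6-methoxy-4H-chromen-4-one F4. Suzuki–Miyaura coupling of F4 with 3 (Pd(PPh3)4, K3PO4, dioxane/H2O) would give 7-(benzyloxy)-6-methoxy-3-(3,4,5-trimethoxyphenyl)-4H-chromen-4-one F5, and hydrogenolysis (H2, Pd/C, EtOAc/THF) would deliver 12.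

Step 3. Conjugate addition of sulfinate at C6 followed by loss of HBr (cine substitution), or ring opening of the pyranone in hot DMSO, may outrun the copper-mediated ipso substitution. The fallback introduces sulfur at the sulfide level and oxidises afterwards; it sets out from 4 and comes back at 6. Palladium-catalysed thioetherification of 4 with thiophenol (Pd2(dba)3, Xantphos, iPr2NEt, dioxane, 100 °C) would give 3-(phenylsulfanyl)-5-(3,4,5-trimethoxyphenyl)-4H-pyran-4-one F6. Oxidation with mCPBA (2.2 equiv, CH2Cl2, 0 °C to rt) would give sulfone 6; the electron-poor ring alkenes should not be epoxidised.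

Step 2. Double arylation and hydroxide-induced ring opening of the electron-poor dibromopyranone may erode the statistical mono-coupling. The fallback differentiates the two halogens instead of relying on stoichiometry; it sets out from 1 and comes back at 4. Monobromination of 1 (Br2, 1.05 equiv, then pyridine) would give 3-bromo-4H-pyran-4-one F7. Iodination by the same addition–elimination pattern (ICl, CH2Cl2, then pyridine) would give 3-bromo-5-iodo-4H-pyran-4-one F8. Coupling of F8 with one equivalent of 3 (Pd(PPh3)4, K3PO4, toluene/H2O, rt to 40 °C) should then occur chemoselectively at the C–I bond to give 4.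

**Further compounds**
F1 | step 6 | 1-(2,4-dihydroxy-5-methoxyphenyl)ethanone | CC(=O)c1cc(OC)c(O)cc1O
F2 | step 6 | 1-[4-(benzyloxy)-2-hydroxy-5-methoxyphenyl]ethanone | CC(=O)c1cc(OC)c(OCc2ccccc2)cc1O
F3 | step 6 | (E)-1-[4-(benzyloxy)-2-hydroxy-5-methoxyphenyl]-3-(dimethylamino)prop-2-en-1-one | CN(C)/C=C/C(=O)c1cc(OC)c(OCc2ccccc2)cc1O
F4 | step 6 | 7-(benzyloxy)-3-iodo-6-methoxy-4H-chromen-4-one | COc1cc2c(=O)c(I)coc2cc1OCc1ccccc1
F5 | step 6 | 7-(benzyloxy)-6-methoxy-3-(3,4,5-trimethoxyphenyl)-4H-chromen-4-one | COc1cc2c(=O)c(-c3cc(OC)c(OC)c(OC)c3)coc2cc1OCc1ccccc1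
F6 | step 3 | 3-(phenylsulfanyl)-5-(3,4,5-trimethoxyphenyl)-4H-pyran-4-one | COc1cc(-c2cocc(Sc3ccccc3)c2=O)cc(OC)c1OC
F7 | step 2 | 3-bromo-4H-pyran-4-one | O=c1ccocc1Br
F8 | step 2 | 3-bromo-5-iodo-4H-pyran-4-one | O=c1c(Br)cocc1I
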